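**Retrosynthetic overview**

1. Triketone ring first: 2,4,6-trihydroxybenzaldehyde 1 → 4-methyl ether 2 → dearomatising triple C-methylation (formyl triketone 3) and loss of the formyl blocker → enol-ether dione 4.
2. The pinane comes from the chiral pool: (+)-α-pinene 5 is converted (via 6, 7, 8, 9) into (−)-nopinone 10, so that pinane C-2 is sp2 when the triketone is attached.
3. Disconnection A (bond between the triketone CH2 carbon and pinane C-2): TiCl4-mediated aldol condensation of 4 with 10, through aldol adduct 11, gives the 2-(pinen-2-yl) enol 12, the stable tautomer of the enetrione.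
4. Disconnection B (cyclopentane, last ring): formal [3+2] of the homoprenyl unit of bromide 13 across the C=C of enetrione 14, generated in the flask from 12 by tautomerisation. The CH2–C-2 bond forms first from the open face, then the triketone carbon closes 5-exo on the prenyl alkene, which also creates the isopropyl group, giving target 15.
5. Attaching the triketone carbon to pinane C-2 before the CH2 places the triketone carbon on the gem-dimethyl face, as the target requires. Closing the triketone carbon onto a pinene C-2 that already carries the CH2 would give the C-2 epimer.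

Assumption: the compound is taken to arise in the plant by dearomatising C-methylation of a phloroglucinol, formation of an enetrione (carbon analogue of an o-quinone methide) and a stepwise formal [3+2] closure of the cyclopentane; the pinane in the given SMILES belongs to the (1R,5R) series of (+)-α-pinene.

**Step 1**
Reactants: 1 2,4,6-trihydroxybenzaldehyde
Product: 2 2,6-dihydroxy-4-methoxybenzaldehyde
Conditions: Me2SO4 (1.0 equiv), K2CO3 (1.1 equiv), acetone, 0 °C to rt
Reagents that add atoms: dimethyl sulfate COS(=O)(=O)OC
Why: Williamson O-methylation; the 4-OH (para to the aldehyde) is the most acidic phenol and the only one not hydrogen-bonded to the carbonyl, so one equivalent of Me2SO4 methylates it selectively, and no stereocentre is involved.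

**Step 2**
Reactants: 2 2,6-dihydroxy-4-methoxybenzaldehyde
Product: 4 5-methoxy-4,6,6-trimethylcyclohex-4-ene-1,3-dione, via formyl triketone 3 (not isolated)
Conditions: MeI (3.3 equiv), NaOMe (4 equiv), MeOH, 0 °C to rt; evaporate; 2 M NaOH aq, 50 °C; then HCl to pH 4
Reagents that add atoms: iodomethane CI
Why: Dearomatising C-methylation of the phenoxide (the laboratory counterpart of the biosynthetic methylations) puts Me2 and Me on the two carbons flanking the OMe carbon and stops there because the enol ether cannot supply a further enolate, while the formyl group blocks the carbon between the carbonyls and is then expelled by hydroxide in a retro-Claisen deformylation; no stereocentre.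

**Step 3**
Reactants: 5 (+)-α-pinene
Product: 8 (+)-β-pinene, via pinenylpotassium 6 (not isolated), via pinenylboronate 7 (not isolated)
Conditions: n-BuLi, KOt-Bu, hexane, rt; B(OMe)3, Et2O, −78 °C to rt; 1 M HCl aq, rt
Reagents that add atoms: none
Why: Schlosser-base allylic metalation of the C-10 methyl, borylation and SE2′ protonolysis of the allylboronate put the proton on C-3 and the double bond exocyclic (contrathermodynamic isomerisation), leaving both bridgehead stereocentres untouched.

**Step 4**
Reactants: 8 (+)-β-pinene
Product: 10 (−)-nopinone, via ozonide 9 (not isolated)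
Conditions: O3, CH2Cl2, −78 °C; Me2S, −78 °C to rt
Reagents that add atoms: ozone [O-][O+]=O
Why: Criegee ozonolysis with reductive work-up removes C-10 as formaldehyde; the bridgehead next to the carbonyl cannot enolise, so both stereocentres are retained.

**Step 5**
Reactants: 4 5-methoxy-4,6,6-trimethylcyclohex-4-ene-1,3-dione; 10 (−)-nopinone
Product: 12 3-hydroxy-5-methoxy-4,4,6-trimethyl-2-(6,6-dimethylbicyclo[3.1.1]hept-2-en-2-yl)cyclohexa-2,5-dien-1-one (pinene stereocentres as in 10), via aldol adduct 11 (not isolated)
Conditions: TiCl4 (2 equiv), pyridine (4 equiv), THF, 0 °C to rt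
Reagents that add atoms: none
Why: Knoevenagel-type aldol condensation under Lehnert conditions (TiCl4/pyridine): the Cl3Ti enolate of the single acidic CH2 of 4 adds to the TiCl4-activated ketone from the CH2-bridge face to give aldol adduct 11 as its Cl3Ti alkoxide, whose tertiary C–O bond, weakened by the adjacent enol, ionises while pyridine removes a C-3 proton (the bridgehead side is blocked by Bredt's rule), so the conjugated 2-alkenyl enol 12 is released directly as the dehydration product; the carbinol centre of 11 is destroyed and no new stereocentre remains.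

**Step 6**
Reactants: 12 2-(pinen-2-yl) enol; 13 5-bromo-2-methylpent-2-ene
Product: 15 target spiro compound CNP0307059.1, via enetrione 14 (not isolated)
Conditions: 13 (3 equiv), (Me3Si)3SiH (1.5 equiv, syringe pump), 1,1'-azobis(cyclohexanecarbonitrile) (0.2 equiv), PhMe, 100 °C
Reagents that add atoms: none
Why: Proposed new method: a thermal 1,5-H shift (enol O–H to pinene C-3) converts 12 into enetrione 14, the silyl radical abstracts Br from 13, and the nucleophilic homoprenyl radical adds (Giese) to the β-carbon of 14, i.e. pinane C-2, from the face of the CH2 bridge away from the gem-dimethyl bridge (as Grignard reagents add to nopinone), which fixes the spiro pinane carbon with the triketone carbon on the gem-dimethyl face; the resulting electrophilic 1,3-dicarbonyl radical then closes 5-exo on the electron-rich trisubstituted alkene through a chair-like Beckwith–Houk transition state that keeps the developing CMe2 centre away from the pinane bridgehead and beside the flat vinylogous-ester carbonyl (setting the isopropyl-bearing carbon and the triketone spiro carbon), and the tertiary radical takes H from (Me3Si)3SiH to give the isopropyl group and carry the chain; the closest known chemistry is the radical [3+2] annulation of homoallyl radicals onto alkylidene malonates and Giese addition to alkylidene 1,3-dicarbonyls.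

**Compound list**

1 | 2,4,6-trihydroxybenzaldehyde | O=Cc1c(O)cc(O)cc1O | starting material
2 | 2,6-dihydroxy-4-methoxybenzaldehyde | COc1cc(O)c(C=O)c(O)c1 | intermediate
3 | 2-(hydroxymethylidene)-5-methoxy-4,6,6-trimethylcyclohex-4-ene-1,3-dione (formyl triketone, enol form) | COC1=C(C)C(=O)C(=CO)C(=O)C1(C)C | intermediate
4 | 5-methoxy-4,6,6-trimethylcyclohex-4-ene-1,3-dione | COC1=C(C)C(=O)CC(=O)C1(C)C | intermediate
5 | (+)-α-pinene, (1R,5R)-2,6,6-trimethylbicyclo[3.1.1]hept-2-ene | CC1=CC[C@@H]2C[C@H]1C2(C)C | starting material
6 | pinenylpotassium (allylpotassium at C-10 of 5, bridgeheads as in 5) | [K]CC1=CC[C@@H]2C[C@H]1C2(C)C | intermediate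
7 | dimethyl (pin-2-en-10-yl)boronate (bridgeheads as in 5) | COB(OC)CC1=CC[C@@H]2C[C@H]1C2(C)C | intermediate
8 | (+)-β-pinene, (1R,5R)-6,6-dimethyl-2-methylidenebicyclo[3.1.1]heptane | C=C1CC[C@@H]2C[C@H]1C2(C)C | intermediate
9 | β-pinene ozonide (1,2,4-trioxolane spiro-fused at pinane C-2, both spiro epimers, bridgeheads as in 8) | C1OC2(OO1)CC[C@@H]1C[C@H]2C1(C)C | intermediate
10 | (−)-nopinone, (1S,5R)-6,6-dimethylbicyclo[3.1.1]heptan-2-one | O=C1CC[C@@H]2C[C@H]1C2(C)C | intermediate
11 | aldol adduct: 3-hydroxy-2-(2-hydroxy-6,6-dimethylbicyclo[3.1.1]heptan-2-yl)-5-methoxy-4,4,6-trimethylcyclohexa-2,5-dien-1-one (formed as its Cl3Ti alkoxide; dione carbon on the CH2-bridge face of pinane C-2, OH on the gem-dimethyl face; bridgeheads as in 10) | COC1=C(C)C(=O)C(=C(O)C1(C)C)[C@]2(O)CC[C@@H]3C[C@H]2C3(C)C | intermediate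
12 | 3-hydroxy-5-methoxy-4,4,6-trimethyl-2-(6,6-dimethylbicyclo[3.1.1]hept-2-en-2-yl)cyclohexa-2,5-dien-1-one (bridgeheads as in 10) | COC1=C(C)C(=O)C(C2=CC[C@@H]3C[C@H]2C3(C)C)=C(O)C1(C)C | intermediate
13 | 5-bromo-2-methylpent-2-ene | CC(C)=CCCBr | starting material
14 | enetrione: 2-(6,6-dimethylbicyclo[3.1.1]heptan-2-ylidene)-5-methoxy-4,6,6-trimethylcyclohex-4-ene-1,3-dione (bridgeheads as in 10, alkene geometry irrelevant) | COC1=C(C)C(=O)C(=C2CC[C@@H]3C[C@H]2C3(C)C)C(=O)C1(C)C | intermediate
15 | target: cyclopentane spiro-fused to pinane C-2 (R; CH2 on the CH2-bridge face, triketone carbon on the gem-dimethyl face; C-1 S, C-5 R) and to the 5-methoxy-4,6,6-trimethylcyclohex-4-ene-1,3-dione ring at its C-2 (R), with isopropyl on the adjacent cyclopentane carbon (R), cis to the vinylogous-ester carbonyl | COC1=C(C)C(=O)[C@@]2(C(=O)C1(C)C)[C@@H](C(C)C)CC[C@@]21CC[C@@H]2C[C@H]1C2(C)C | target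

**Step count and risks**

Total steps: 6. Longest linear sequence: 4 steps (1 → 2 → 4 → 12 → 15, or 5 → 8 → 10 → 12 → 15).

Most likely to fail, first: step 6. The radical must add to a fully substituted β-carbon next to a bridgehead, the 1,3-dicarbonyl radical may be reduced before it cyclises, and selectivity at the triketone spiro carbon rests only on the steric difference between the two carbonyl arms. Fallback, setting out from 12 and returning at 15: the two C–C bonds are made in separate operations of opposite redox sense. Zinc dust/CuI in aqueous ethanol under sonication (Luche-type radical conjugate addition) adds the homoprenyl group of 13 to 14, the enetrione tautomer of 12, and the 1,3-dicarbonyl radical is reduced to the bromozinc enolate before it can cyclise, giving the open-chain 2-[2-(4-methylpent-3-enyl)pinan-2-yl] triketone enol F1. Mn(OAc)3·2H2O/Cu(OAc)2 in AcOH at 50 °C then generates the same carbon radical from the trivalent manganese enolate; 5-exo closure follows and divalent copper oxidises the tertiary radical to the isopropenyl spirocycle F2. H2, Pd/C, EtOAc saturates the 1,1-disubstituted alkene (the tetrasubstituted enol ether is inert) to give 15.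

Second: step 5. The ketone is hindered and TiCl4 may attack the methyl enol ether. Fallback, setting out from 10 and 4 and returning at 12: LiN(SiMe3)2 then PhNTf2 (THF, −78 °C) converts 10 into the nopinone enol triflate F3 (only C-3 can enolise). A Pd2(dba)3/t-BuXPhos/K3PO4 coupling in dioxane at 80 °C (zerovalent palladium α-alkenylation of the cyclic 1,3-dione, by analogy with its α-arylation) joins F3 to 4 and gives 12 directly without a condensation.

Third: step 2. O-methylation or incomplete C-methylation can compete, and the formyl group must leave without hydrolysis of the enol ether. Fallback, setting out from 3 (isolated by acidic work-up after the methylation) and returning at 4: benzene-1,2-diamine in EtOH at 50 °C condenses with the hydroxymethylidene carbon to give the aminoanilino enaminone F4. Its second NH2 closes on the same carbon and expels the triketone as its enol, so the formyl carbon leaves under neutral conditions.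

**Further compounds**

F1 | step 6 | 3-hydroxy-5-methoxy-4,4,6-trimethyl-2-[2-(4-methylpent-3-enyl)-6,6-dimethylbicyclo[3.1.1]heptan-2-yl]cyclohexa-2,5-dien-1-one (side chain on the CH2-bridge face of pinane C-2) | COC1=C(C)C(=O)C(=C(O)C1(C)C)[C@@]2(CCC=C(C)C)CC[C@@H]3C[C@H]2C3(C)C
F2 | step 6 | isopropenyl analogue of 15 (prop-1-en-2-yl in place of isopropyl, same configuration) | COC1=C(C)C(=O)[C@@]2(C(=O)C1(C)C)[C@@H](C(C)=C)CC[C@@]21CC[C@@H]2C[C@H]1C2(C)C
F3 | step 5 | 6,6-dimethylbicyclo[3.1.1]hept-2-en-2-yl trifluoromethanesulfonate (bridgeheads as in 10) | O=S(=O)(OC1=CC[C@@H]2C[C@H]1C2(C)C)C(F)(F)F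
F4 | step 2 | 2-{[(2-aminophenyl)amino]methylidene}-5-methoxy-4,6,6-trimethylcyclohex-4-ene-1,3-dione | COC1=C(C)C(=O)C(=CNc2ccccc2N)C(=O)C1(C)C
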